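**Plan**

- Retrosynthesis: the C5 methylene and the C6 and C8 hydrogens are traced back to a ring A enone. C3–C8, C4–C5 and C5–C6 are then cut together (allenic Pauson–Khand), followed by C27–C2 (allenylation of a ketone), C9–C8 (acetylide alkylation), C13–C11 (enolate allylation) and the Robinson bonds C15–C14 and C26–C25.
- Forward: ring D is the bought cyclopentanone and ring C is annulated onto it. The C13 side chain and the trans-hydrindane are set, the allene is placed on C27, and rings A (C3, C4, C5, C6, C8) and B (C2, C3, C8, C9, C10, C11, C13, C27) close together. Ring A is then reduced and deoxygenated.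
- Enabling feature: C3 belongs to ring A and to ring B and is one end of the C2=C3 alkene. This is the 4-alkylidenecyclopentenone pattern left by an allene that reacted through its distal π-bond with a tethered alkyne and CO.
- Stereochemistry: C15 by catalytic asymmetric Michael addition; C25 and C21 by hydrogenation anti to the C15 ester; C11 by ligand control in an iridium allylation; C13 and C6 by equilibration; C27 by equatorial attack on the ring ketone; C8 by hydrogenation anti to the C9–C11 bridge; C2=C3 geometry by ring B.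

Key step: step 15

Remark: locants are those of the target SMILES read left to right (C1 … O28), β is the face of the C15 carboxyl group, and C21 is carried as an epimer mixture in 4–12 because step 7 turns it into an alkene carbon.

Step 1
Reactants: 1 methyl 2-oxocyclopentane-1-carboxylate; 2 2-iodopropane
Product: 4 methyl 2-oxo-3-(propan-2-yl)cyclopentane-1-carboxylate, via dilithium dianion 3 (not isolated)
Conditions: LDA (2.2 equiv), THF, 0 °C; 2, DMPU, 0 °C to rt; aq HCl
Reagents that add atoms: none
Why: γ-Alkylation of a β-keto ester dianion, which reacts only at its more basic C21 carbanion, with DMPU pushing the slow secondary iodide; no lasting stereocentre is set because C21 later becomes sp2.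

Step 2
Reactants: 4 methyl 2-oxo-3-(propan-2-yl)cyclopentane-1-carboxylate; 5 but-3-en-2-one
Product: 6 methyl (1S)-2-oxo-1-(3-oxobutyl)-3-(propan-2-yl)cyclopentane-1-carboxylate (C21 epimers)
Conditions: 5 (1.5 equiv), [Pd(BINAP)(OH2)2](OTf)2 (5 mol %, the BINAP antipode that gives 1S), THF, −20 °C
Reagents that add atoms: none
Why: Catalytic enantioselective Michael addition of a chelated β-keto ester enolate to an enone, in which the chiral palladium enolate shields one face of C15 so the quaternary centre should form as (S) whatever the configuration of the remote C21.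

Step 3
Reactants: 6 methyl (1S)-2-oxo-1-(3-oxobutyl)-3-(propan-2-yl)cyclopentane-1-carboxylate
Product: 7 methyl (7aS)-5-oxo-3-(propan-2-yl)-2,3,5,6,7,7a-hexahydro-1H-indene-7a-carboxylate (C26=C25 enone; C21 epimers)
Conditions: p-TsOH·H2O (10 mol %), toluene, reflux, Dean–Stark
Reagents that add atoms: none
Why: Second stage of the Robinson annulation, an acid-catalysed intramolecular aldol condensation of the methyl ketone onto the ring ketone C25 that closes ring C and cannot touch the quaternary C15.

Step 4
Reactants: 7 Robinson enone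
Product: 9 methyl (7aS)-3-(propan-2-yl)-5-(trimethylsilyloxy)-2,3,7,7a-tetrahydro-1H-indene-7a-carboxylate, via lithium dienolate 8 (not isolated)
Conditions: LDA, THF, −78 °C; TMSCl, −78 to 0 °C
Reagents that add atoms: chlorotrimethylsilane, C[Si](C)(C)Cl
Why: Kinetic α′-deprotonation of an enone at C13 gives the cross-conjugated dienolate, which is trapped on oxygen as the silyl enol ether while the ester on quaternary C15 stays inert at −78 °C.

Step 5
Reactants: 10 (E)-but-2-en-1-ol
Product: 11 (E)-but-2-en-1-yl methyl carbonate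
Conditions: ClCO2Me, pyridine, CH2Cl2, 0 °C
Reagents that add atoms: methyl chloroformate, COC(=O)Cl
Why: Acylation of a primary allylic alcohol with a chloroformate gives the carbonate leaving group needed for iridium allylation without touching the alkene.

Step 6
Reactants: 9 silyl dienol ether; 11 (E)-but-2-en-1-yl methyl carbonate
Product: 12 methyl (7aS)-6-[(2S)-but-3-en-2-yl]-5-oxo-3-(propan-2-yl)-2,3,5,6,7,7a-hexahydro-1H-indene-7a-carboxylate (chain 13α; C21 epimers)
Conditions: [Ir(cod)Cl]2 (2 mol %), BINOL-derived bis(1-phenylethyl)amine phosphoramidite (4 mol %, the antipode that gives 11S), KF, 18-crown-6, THF, 50 °C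
Reagents that add atoms: none
Why: Iridium-catalysed branched-selective asymmetric allylic alkylation of a fluoride-released silyl enolate, in which the cyclometalated Ir–phosphoramidite fixes the face of the π-crotyl terminus and so sets C11 as (S) by ligand control, while C13 is attacked anti to the pseudoaxial ester and stays epimerisable.

Step 7
Reactants: 12 allylated enone
Product: 13 C27 ethylene ketal with the ring alkene moved to C25=C21 and a 13α-[(2S)-but-3-en-2-yl] chain
Conditions: HOCH2CH2OH, p-TsOH (cat.), benzene, reflux, Dean–Stark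
Reagents that add atoms: ethane-1,2-diol, OCCO
Why: Acid-catalysed acetalisation of a conjugated enone with double-bond migration (as Δ4-3-keto steroids give Δ5-ketals) runs through the dienol ether and C26 protonation, which protects C27, parks the alkene at C25=C21 and erases the C21 mixture.

Step 8
Reactants: 13 vinyl ketal
Product: 15 13α-[(2S)-4-hydroxybutan-2-yl] ketal alcohol (C25=C21 alkene kept), via alkylborane 14 (not isolated)
Conditions: 9-BBN, THF, 0 °C to rt; NaOH, H2O2, 0 °C
Reagents that add atoms: hydrogen peroxide, OO; 9-borabicyclo[3.3.1]nonane, B1C2CCCC1CCC2 (boron in 14 only)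
Why: Anti-Markovnikov hydroboration–oxidation in which 9-BBN adds only to the monosubstituted vinyl group and leaves the tetrasubstituted ring alkene, the ester and the ketal alone.

Step 9
Reactants: 15 ketal alcohol
Product: 16 trans-hydrindane ketal alcohol (25α-H, 21β-isopropyl, 15β-CO2Me, 13α-[(2S)-4-hydroxybutan-2-yl])
Conditions: H2 (50 bar), PtO2, EtOAc, rt
Reagents that add atoms: none
Why: Heterogeneous syn-hydrogenation of the tetrasubstituted C25=C21 alkene from the α-face, opposite the angular C15 ester (the sense seen with Δ14-steroids), should deliver 25α-H and 21α-H together and so set the trans ring fusion and the 21β-isopropyl group.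

Step 10
Reactants: 16 trans-hydrindane ketal alcohol
Product: 17 13α-[(2S)-4-iodobutan-2-yl] ketal iodide
Conditions: I2, PPh3, imidazole, CH2Cl2, 0 °C
Reagents that add atoms: iodine, II
Why: Appel iodination of the primary alcohol under imidazole buffering, which the ketal tolerates.

Step 11
Reactants: 17 ketal iodide; 18 prop-1-ynyllithium
Product: 19 13α-[(2S)-hept-5-yn-2-yl] ketal
Conditions: THF–DMPU, −20 °C to rt
Reagents that add atoms: none
Why: SN2 alkylation of a lithium acetylide with a primary iodide forms C9–C8 and completes the side chain, while the C27 ketal and the neopentyl-type ester do not react.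

Step 12
Reactants: 19 alkyne ketal
Product: 20 methyl 13α-[(2S)-hept-5-yn-2-yl]-21β-isopropyl-27-oxo-trans-hydrindane-15β-carboxylate (25α-H)
Conditions: 2 M HCl, THF, 40 °C; then NaOMe (0.2 equiv), MeOH, rt
Reagents that add atoms: water, O
Why: Acetal hydrolysis followed by base equilibration of the α-centre, in which the C13 branch settles equatorial (α) because the axial epimer would be syn-axial to the C15 ester.

Step 13
Reactants: 20 ring ketone; 21 1-bromobut-2-yne
Product: 22 allenyl carbinol (27α-OH, 27β-buta-2,3-dien-2-yl)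
Conditions: In powder, THF, 50 °C
Reagents that add atoms: none
Why: Indium-mediated Barbier reaction in which the but-2-ynylindium species adds through its γ-carbon (SE2′) to give the allenyl carbinol, entering C27 along the equatorial trajectory, trans to the C13 branch and clear of the axial 14α and 25α hydrogens, so that the hydroxyl ends up axial (27α).

Step 14
Reactants: 22 allenyl carbinol
Product: 23 triethylsilyl ether of 22 (allenyne precursor)
Conditions: TESOTf, 2,6-lutidine, CH2Cl2, −78 to 0 °C
Reagents that add atoms: triethylsilyl trifluoromethanesulfonate, CC[Si](CC)(CC)OS(=O)(=O)C(F)(F)F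
Why: Silylation of a hindered tertiary alcohol with a silyl triflate and a non-nucleophilic base, to which the allene, the alkyne and the ester are inert.

Step 15
Reactants: 23 allenyne silyl ether
Product: 24 tetracyclic dienone (C5 ketone, C6=C8 and C2=C3 alkenes, 27α-OTES, methyl ester)
Conditions: [Rh(CO)2Cl]2 (10 mol %), CO (1 atm), toluene (0.005 M), 90 °C
Reagents that add atoms: carbon monoxide, [C-]#[O+]
Why: Rh(I) binds the C6≡C8 alkyne and the distal C3=C4 π-bond of the allene, oxidative cyclisation forms C3–C8 in a rhodacyclopentene, CO inserts and reductive elimination completes C4–C5 and C5–C6. The closest known reaction type is the Rh(I)-catalysed allenic Pauson–Khand reaction through the distal double bond, routine for bicyclo[5.3.0] products and documented for bicyclo[6.3.0]undecadienones. Ring A (C3, C4, C5, C6, C8) arises from the [2+2+1] itself, and ring B (C2, C3, C8, C9, C10, C11, C13, C27) is closed by the tether, formally an 8-exo attack of C8 on the central allene carbon C3 within the metallacycle. No stereocentre is created: C6 and C8 are sp2 in the product and the C2=C3 geometry (C27 cis to C8) is dictated by the ring. The step needs distal over proximal π-bond selectivity and cyclisation over oligomerisation; the first is secured by Rh(I) and the fully substituted proximal carbon C2, the second by high dilution, the trans-diequatorial C13 and C27 arms on the rigid trans-hydrindane and the gem-disubstituent effect of the silyl ether and the C11 methyl.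

Step 16
Reactants: 24 silylated dienone
Product: 25 27α-hydroxy dienone
Conditions: HF·pyridine, pyridine, THF, 0 °C to rt
Reagents that add atoms: none
Why: Fluoride-driven Si–O cleavage under buffered conditions spares the tertiary allylic alcohol and the dienone and frees the small 27α-hydroxyl, which opens the α-face for the next step.

Step 17
Reactants: 25 hydroxy dienone
Product: 26 6β-methyl-8α-H ketone (C6 methyl cis to C9; C2=C3 kept)
Conditions: H2 (1 atm), 10 % Pd/C, EtOAc, rt
Reagents that add atoms: none
Why: Catalytic syn-hydrogenation of the cyclopentenone C6=C8 bond from the α-face, which is away from the C9–C10–C11 bridge arching over the β-face of the planar dienone and is the face where the axial C27 hydroxyl can anchor to the catalyst, should set 8α-H (and kinetically 6α-H), while the tetrasubstituted C2=C3 alkene is screened by the quaternary C27.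

Step 18
Reactants: 26 cis ketone
Product: 27 6α-methyl-8α-H ketone (C6 methyl trans to C9)
Conditions: DBU, toluene, 40 °C
Reagents that add atoms: none
Why: Base-mediated epimerisation through the C5 enolate places the C6 methyl trans to C9, the thermodynamic arrangement of a 2,3-disubstituted cyclopentanone, and the bulky amidinium ion reprotonates C4 and C6 but hardly the congested C2, which should keep the β,γ-alkene in place.

Step 19
Reactants: 27 trans ketone
Product: 28 C5 alcohol (C5 epimers)
Conditions: NaBH4, MeOH, 0 °C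
Reagents that add atoms: none
Why: Borohydride reduction of the cyclopentanone gives the C5 alcohol, whose configuration does not matter, without touching the ester or the alkene.

Step 20
Reactants: 28 C5 alcohol
Product: 29 C5 O-phenyl thiocarbonate
Conditions: PhOC(S)Cl, pyridine, DMAP (cat.), CH2Cl2, rt
Reagents that add atoms: O-phenyl carbonochloridothioate, S=C(Cl)Oc1ccccc1
Why: Thioacylation of the secondary alcohol (first stage of the Barton–McCombie deoxygenation), which the congested tertiary C27 alcohol should not undergo.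

Step 21
Reactants: 29 thiocarbonate
Product: 30 methyl sesterfisherate
Conditions: Bu3SnH, AIBN (cat.), toluene, 90 °C
Reagents that add atoms: none
Why: Barton–McCombie radical deoxygenation in which the secondary C5 radical is reduced by the stannane, 3-exo attack on C2=C3 being uncompetitive because it would build a bicyclo[2.1.0] unit.

Step 22
Reactants: 30 methyl sesterfisherate
Product: 31 sesterfisheric acid
Conditions: NaSEt, DMF, 90 °C; cold 0.5 M HCl to pH 4
Reagents that add atoms: none
Why: SN2 demethylation of the hindered angular ester by thiolate at the methyl carbon is indifferent to the crowded acyl carbon and spares the tertiary allylic alcohol.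

**Compound list**

1 | methyl 2-oxocyclopentane-1-carboxylate | COC(=O)C1CCCC1=O | starting material
2 | 2-iodopropane | CC(C)I | starting material
3 | dilithium dianion of 1 (not isolated) | [Li+].[Li+].COC(=O)C1=C([O-])[CH-]CC1 | intermediate
4 | methyl 2-oxo-3-(propan-2-yl)cyclopentane-1-carboxylate (racemic diastereomer mixture) | COC(=O)C1CCC(C(C)C)C1=O | intermediate
5 | but-3-en-2-one | CC(=O)C=C | starting material
6 | methyl (1S)-2-oxo-1-(3-oxobutyl)-3-(propan-2-yl)cyclopentane-1-carboxylate (C21 epimers) | CC(=O)CC[C@@]1(C(=O)OC)CCC(C(C)C)C1=O | intermediate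
7 | methyl (7aS)-5-oxo-3-(propan-2-yl)-2,3,5,6,7,7a-hexahydro-1H-indene-7a-carboxylate (C21 epimers) | O=C1CC[C@@]2(C(=O)OC)CCC(C(C)C)C2=C1 | intermediate
8 | lithium C27–O/C13 dienolate of 7 (not isolated) | [Li+].[O-]C1=CC[C@@]2(C(=O)OC)CCC(C(C)C)C2=C1 | intermediate
9 | methyl (7aS)-3-(propan-2-yl)-5-(trimethylsilyloxy)-2,3,7,7a-tetrahydro-1H-indene-7a-carboxylate (C21 epimers) | C[Si](C)(C)OC1=CC[C@@]2(C(=O)OC)CCC(C(C)C)C2=C1 | intermediate
10 | (E)-but-2-en-1-ol | C/C=C/CO | starting material
11 | (E)-but-2-en-1-yl methyl carbonate | C/C=C/COC(=O)OC | intermediate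
12 | methyl (7aS)-6-[(2S)-but-3-en-2-yl]-5-oxo-3-(propan-2-yl)-2,3,5,6,7,7a-hexahydro-1H-indene-7a-carboxylate (chain 13α; C21 epimers; any 13-epimer converges in step 12) | C=C[C@H](C)[C@H]1C[C@@]2(C(=O)OC)CCC(C(C)C)C2=CC1=O | intermediate
13 | C27 ethylene ketal, C25=C21 alkene, 13α-[(2S)-but-3-en-2-yl], 15β-CO2Me | C=C[C@H](C)[C@H]1C[C@@]2(C(=O)OC)CCC(C(C)C)=C2CC13OCCO3 | intermediate
14 | B-alkyl-9-borabicyclo[3.3.1]nonane adduct of 13, boron on C9 (not isolated) | C1CCC2CCCC1B2CC[C@H](C)[C@H]1C[C@@]2(C(=O)OC)CCC(C(C)C)=C2CC13OCCO3 | intermediate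
15 | ketal alcohol, C25=C21 alkene, 13α-[(2S)-4-hydroxybutan-2-yl] | OCC[C@H](C)[C@H]1C[C@@]2(C(=O)OC)CCC(C(C)C)=C2CC13OCCO3 | intermediate
16 | trans-hydrindane ketal alcohol (25α-H, 21β-isopropyl, 15β-CO2Me, 13α chain) | OCC[C@H](C)[C@H]1C[C@@]2(C(=O)OC)CC[C@H](C(C)C)[C@@H]2CC13OCCO3 | intermediate
17 | trans-hydrindane ketal iodide, 13α-[(2S)-4-iodobutan-2-yl] | ICC[C@H](C)[C@H]1C[C@@]2(C(=O)OC)CC[C@H](C(C)C)[C@@H]2CC13OCCO3 | intermediate
18 | prop-1-ynyllithium | [Li]C#CC | starting material
19 | trans-hydrindane ketal, 13α-[(2S)-hept-5-yn-2-yl] | CC#CCC[C@H](C)[C@H]1C[C@@]2(C(=O)OC)CC[C@H](C(C)C)[C@@H]2CC13OCCO3 | intermediate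
20 | methyl 13α-[(2S)-hept-5-yn-2-yl]-21β-isopropyl-27-oxo-trans-hydrindane-15β-carboxylate (25α-H) | CC#CCC[C@H](C)[C@H]1C[C@@]2(C(=O)OC)CC[C@H](C(C)C)[C@@H]2CC1=O | intermediate
21 | 1-bromobut-2-yne | CC#CCBr | starting material
22 | allenyl carbinol (27α-OH, 27β-buta-2,3-dien-2-yl) | CC#CCC[C@H](C)[C@H]1C[C@@]2(C(=O)OC)CC[C@H](C(C)C)[C@@H]2C[C@]1(O)C(C)=C=C | intermediate
23 | triethylsilyl ether of 22 (Pauson–Khand precursor) | CC#CCC[C@H](C)[C@H]1C[C@@]2(C(=O)OC)CC[C@H](C(C)C)[C@@H]2C[C@]1(O[Si](CC)(CC)CC)C(C)=C=C | intermediate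
24 | tetracyclic dienone (C5 ketone, C6=C8, C2=C3 with C27 cis to C8, 27α-OTES) | C/C1=C2\CC(=O)C(C)=C2CC[C@H](C)[C@H]2C[C@@]3(C(=O)OC)CC[C@H](C(C)C)[C@@H]3C[C@]12O[Si](CC)(CC)CC | intermediate
25 | 27α-hydroxy dienone | C/C1=C2\CC(=O)C(C)=C2CC[C@H](C)[C@H]2C[C@@]3(C(=O)OC)CC[C@H](C(C)C)[C@@H]3C[C@]12O | intermediate
26 | 6β-methyl-8α-H C5 ketone (cis) | C/C1=C2\CC(=O)[C@H](C)[C@@H]2CC[C@H](C)[C@H]2C[C@@]3(C(=O)OC)CC[C@H](C(C)C)[C@@H]3C[C@]12O | intermediate
27 | 6α-methyl-8α-H C5 ketone (trans) | C/C1=C2\CC(=O)[C@@H](C)[C@@H]2CC[C@H](C)[C@H]2C[C@@]3(C(=O)OC)CC[C@H](C(C)C)[C@@H]3C[C@]12O | intermediate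
28 | C5 alcohol (C5 epimers) | C/C1=C2\CC(O)[C@@H](C)[C@@H]2CC[C@H](C)[C@H]2C[C@@]3(C(=O)OC)CC[C@H](C(C)C)[C@@H]3C[C@]12O | intermediate
29 | C5 O-phenyl thiocarbonate (C5 epimers) | C/C1=C2\CC(OC(=S)Oc4ccccc4)[C@@H](C)[C@@H]2CC[C@H](C)[C@H]2C[C@@]3(C(=O)OC)CC[C@H](C(C)C)[C@@H]3C[C@]12O | intermediate
30 | methyl sesterfisherate | C/C1=C2\CC[C@@H](C)[C@@H]2CC[C@H](C)[C@H]2C[C@@]3(C(=O)OC)CC[C@H](C(C)C)[C@@H]3C[C@]12O | intermediate
31 | sesterfisheric acid | C/C1=C2\CC[C@@H](C)[C@@H]2CC[C@H](C)[C@H]2C[C@@]3(C(=O)O)CC[C@H](C(C)C)[C@@H]3C[C@]12O | target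

**Count and risks**

Total: 22 steps. Longest linear sequence: 21 steps (steps 1–4 and 6–22 from 1); step 5 is a one-step branch.

1. Step 15, the eight-membered ring closure. The rhodacycle that must span C3 and C8 may form slowly, so that oligomerisation or rhodium-catalysed cycloisomerisation of the allenyne consumes 23. The fallback leaves rhodium catalysis for a stoichiometric molybdenum-mediated allenic cyclocarbonylation: 23 with Mo(CO)6 and DMSO in toluene at 100 °C, where CO comes from the metal and 1,1-disubstituted allenes are known to react through the external π-bond. It sets out from 23, comes back at 24 and makes no new compound (F0).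

2. Step 18, the C6 equilibration. Under base the C4 dienolate may reprotonate at C2, so that the C2=C3 alkene drifts into conjugation with the ketone before the C6 epimers have equilibrated. The fallback brings the C6 methyl in last, under kinetic control, and sets out from iodide 17. Lithium acetylide–ethylenediamine in DMSO should give the terminal alkyne ketal F1. Acid hydrolysis and NaOMe equilibration should give the ketone F2. Indium and 1-bromobut-2-yne should give the allenyl carbinol F3, and TESOTf the silyl ether F4. The same Rh(I) cyclocarbonylation should give the C6-unsubstituted dienone F5, and HF·pyridine the hydroxy dienone F6. Conjugate reduction with [(Ph3P)CuH]6 in the presence of TMSCl should give the C5–C6 trimethylsilyl enol ether F7 with 8α-H. MeLi then MeI alkylates the regiodefined enolate anti to C9, and the route is rejoined at 27.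

3. Step 9, hydrogenation of the tetrasubstituted alkene. Uptake may be slow, the alkene may migrate on the catalyst, or hydrogen may add from the ester face, giving cis-fused or 21α-isopropyl material. The fallback is a hydroxyl-directed homogeneous hydrogenation and sets out from enone 12. KOt-Bu in t-BuOH followed by an AcOH quench should give the β,γ-unsaturated ketone F8, and L-Selectride the axial 27α-alcohol F9. 9-BBN then NaOH/H2O2 should give the diol F10. [Ir(cod)(PCy3)(py)]PF6 and H2 should deliver hydrogen from the hydroxyl-bearing α-face to give the trans-fused diol F11. I2/PPh3/imidazole at −20 °C should convert the primary alcohol into the iodo alcohol F12, and excess prop-1-ynyllithium should give the alkynol F13. Oxidation with DMP rejoins the route at 20.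

**Further compounds**

F0 | step 15 | none | none
F1 | step 18 | terminal alkyne ketal, 13α-[(2S)-hex-5-yn-2-yl] | C#CCC[C@H](C)[C@H]1C[C@@]2(C(=O)OC)CC[C@H](C(C)C)[C@@H]2CC13OCCO3
F2 | step 18 | terminal alkyne C27 ketone | C#CCC[C@H](C)[C@H]1C[C@@]2(C(=O)OC)CC[C@H](C(C)C)[C@@H]2CC1=O
F3 | step 18 | terminal alkyne allenyl carbinol (27α-OH) | C#CCC[C@H](C)[C@H]1C[C@@]2(C(=O)OC)CC[C@H](C(C)C)[C@@H]2C[C@]1(O)C(C)=C=C
F4 | step 18 | triethylsilyl ether of F3 | C#CCC[C@H](C)[C@H]1C[C@@]2(C(=O)OC)CC[C@H](C(C)C)[C@@H]2C[C@]1(O[Si](CC)(CC)CC)C(C)=C=C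
F5 | step 18 | C6-unsubstituted tetracyclic dienone (27α-OTES) | C/C1=C2\CC(=O)C=C2CC[C@H](C)[C@H]2C[C@@]3(C(=O)OC)CC[C@H](C(C)C)[C@@H]3C[C@]12O[Si](CC)(CC)CC
F6 | step 18 | C6-unsubstituted 27α-hydroxy dienone | C/C1=C2\CC(=O)C=C2CC[C@H](C)[C@H]2C[C@@]3(C(=O)OC)CC[C@H](C(C)C)[C@@H]3C[C@]12O
F7 | step 18 | C5–C6 trimethylsilyl enol ether (8α-H) | C/C1=C2\CC(O[Si](C)(C)C)=C[C@@H]2CC[C@H](C)[C@H]2C[C@@]3(C(=O)OC)CC[C@H](C(C)C)[C@@H]3C[C@]12O
F8 | step 9 | β,γ-unsaturated ketone (C25=C21 alkene, C27 ketone, 13α-[(2S)-but-3-en-2-yl]) | C=C[C@H](C)[C@H]1C[C@@]2(C(=O)OC)CCC(C(C)C)=C2CC1=O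
F9 | step 9 | 27α-alcohol (C25=C21 alkene) | C=C[C@H](C)[C@H]1C[C@@]2(C(=O)OC)CCC(C(C)C)=C2C[C@H]1O
F10 | step 9 | diol (27α-OH, primary C9-OH, C25=C21 alkene) | OCC[C@H](C)[C@H]1C[C@@]2(C(=O)OC)CCC(C(C)C)=C2C[C@H]1O
F11 | step 9 | trans-fused diol (25α-H, 21β-isopropyl) | OCC[C@H](C)[C@H]1C[C@@]2(C(=O)OC)CC[C@H](C(C)C)[C@@H]2C[C@H]1O
F12 | step 9 | trans-fused iodo alcohol (27α-OH) | ICC[C@H](C)[C@H]1C[C@@]2(C(=O)OC)CC[C@H](C(C)C)[C@@H]2C[C@H]1O
F13 | step 9 | trans-fused alkynol (27α-OH, 13α-[(2S)-hept-5-yn-2-yl]) | CC#CCC[C@H](C)[C@H]1C[C@@]2(C(=O)OC)CC[C@H](C(C)C)[C@@H]2C[C@H]1O
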